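**Retrosynthetic overview**

1. Target 23 is a flavonol in which only ring C has to be built. It is opened at O1–C2 and at the C2–C3 bond, the bond joining the oxygen-bearing C3 to the C2 that carries ring B; O1 must be the ring-A oxygen next to the C8 methoxy group.
2. This leads to aryl ester 18: an ω-silyloxy aryl ketone whose ortho oxygen beside the methoxy group carries the 4-silyloxy-3-methoxybenzoyl unit, while the other ortho oxygen (future O5) is blocked as a MOM ether.
3. Ester 18 is made from acid 17 (from vanillic acid 15) and phenol 14. Phenol 14 comes from the symmetric arene 7 by ortho-lithiation/acylation with Weinreb amide 9, debenzylation and para-selective O-prenylation with 13.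
4. Arene 7 comes from methyl 4-O-methylgallate 1 by benzylation, ester → aldehyde, Dakin-type Baeyer–Villiger oxidation and MOM protection.
5. Ring order: rings A and B are bought, ring C is the only ring formed (step 12); fluoride and then dilute acid unmask 23.

Key step: step 12

Remark on the chemistry: the target has no stereocentre. The sp3 centres of intermediates 19 and 20 (and of fallback carbinol F3) arise without control, are drawn without configuration and are erased again.

**Route**

Step 1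
Reactants: 1 methyl 3,5-dihydroxy-4-methoxybenzoate
Product: 2 methyl 3,5-bis(benzyloxy)-4-methoxybenzoate
Conditions: BnBr (2.4 equiv), K2CO3 (3 equiv), DMF, 60 °C
Reagents that add atoms: benzyl bromide, BrCc1ccccc1
Why: Williamson etherification of the two equivalent phenoxides, the 4-oxygen being already methylated, so that a single dibenzyl ether is expected.

Step 2
Reactants: 2 methyl 3,5-bis(benzyloxy)-4-methoxybenzoate
Product: 3 [3,5-bis(benzyloxy)-4-methoxyphenyl]methanol
Conditions: LiAlH4 (1.2 equiv), THF, 0 °C→rt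
Reagents that add atoms: none
Why: Hydride reduction of the ester to the primary benzylic alcohol, to which the aryl ethers are inert.

Step 3
Reactants: 3 [3,5-bis(benzyloxy)-4-methoxyphenyl]methanol
Product: 4 3,5-bis(benzyloxy)-4-methoxybenzaldehyde
Conditions: activated MnO2 (excess), CH2Cl2, rt
Reagents that add atoms: none
Why: Selective benzylic alcohol oxidation with MnO2, which stops at the aldehyde.

Step 4
Reactants: 4 3,5-bis(benzyloxy)-4-methoxybenzaldehyde
Product: 6 3,5-bis(benzyloxy)-4-methoxyphenol, via aryl formate 5 (not isolated)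
Conditions: mCPBA (1.3 equiv), CH2Cl2, 0 °C→rt; NaHCO3 wash; then K2CO3 (0.1 equiv), MeOH, rt
Reagents that add atoms: 3-chloroperoxybenzoic acid (mCPBA), OOC(=O)c1cccc(Cl)c1
Why: Baeyer–Villiger (Dakin-type) oxidation in which the electron-rich trialkoxyaryl group migrates in preference to hydrogen to give the aryl formate, which mild methanolysis cleaves to the phenol.

Step 5
Reactants: 6 3,5-bis(benzyloxy)-4-methoxyphenol
Product: 7 1,3-bis(benzyloxy)-2-methoxy-5-(methoxymethoxy)benzene
Conditions: MOMCl (1.5 equiv), i-Pr2NEt (2 equiv), CH2Cl2, 0 °C→rt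
Reagents that add atoms: chloromethyl methyl ether (MOMCl), COCCl
Why: O-alkylation of the phenol to the MOM acetal, the group that later directs lithiation and blocks the future O5.

Step 6
Reactants: 8 ethyl 2-[(tert-butyldimethylsilyl)oxy]acetate
Product: 9 2-[(tert-butyldimethylsilyl)oxy]-N-methoxy-N-methylacetamide
Conditions: MeNH(OMe)·HCl (1.5 equiv), i-PrMgCl (3.0 equiv), THF, −20→0 °C
Reagents that add atoms: N,O-dimethylhydroxylamine hydrochloride, CNOC.Cl
Why: Weinreb amide formation by aminolysis of the ester with the chloromagnesium amide of N,O-dimethylhydroxylamine, conditions that leave the silyl ether untouched.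

Step 7
Reactants: 7 1,3-bis(benzyloxy)-2-methoxy-5-(methoxymethoxy)benzene; 9 2-[(tert-butyldimethylsilyl)oxy]-N-methoxy-N-methylacetamide
Product: 11 1-[2,4-bis(benzyloxy)-3-methoxy-6-(methoxymethoxy)phenyl]-2-[(tert-butyldimethylsilyl)oxy]ethan-1-one, via aryllithium 10 (not isolated)
Conditions: n-BuLi (1.1 equiv), THF, −20→0 °C; then 9 (1.3 equiv), −78→0 °C; NH4Cl (aq)
Reagents that add atoms: n-butyllithium, [Li]CCCC (supplies the lithium of 10; no atom of it remains in 11)
Why: Directed ortho-metalation at the ring position flanked by the MOM and benzyl ethers (the two ring C–H are symmetry-equivalent), followed by single addition of the aryllithium to the Weinreb amide, whose chelated tetrahedral adduct prevents over-addition.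

Step 8
Reactants: 11 1-[2,4-bis(benzyloxy)-3-methoxy-6-(methoxymethoxy)phenyl]-2-[(tert-butyldimethylsilyl)oxy]ethan-1-one
Product: 12 2-[(tert-butyldimethylsilyl)oxy]-1-[2,4-dihydroxy-3-methoxy-6-(methoxymethoxy)phenyl]ethan-1-one
Conditions: H2 (1 atm), 10% Pd/C, EtOAc, rt
Reagents that add atoms: none
Why: Catalytic hydrogenolysis of both benzyl aryl ethers, under which the MOM acetal, the silyl ether and the hindered electron-rich aryl ketone should persist.

Step 9
Reactants: 12 2-[(tert-butyldimethylsilyl)oxy]-1-[2,4-dihydroxy-3-methoxy-6-(methoxymethoxy)phenyl]ethan-1-one; 13 prenyl bromide (1-bromo-3-methylbut-2-ene)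
Product: 14 2-[(tert-butyldimethylsilyl)oxy]-1-{2-hydroxy-3-methoxy-6-(methoxymethoxy)-4-[(3-methylbut-2-en-1-yl)oxy]phenyl}ethan-1-one
Conditions: 13 (1.05 equiv), K2CO3 (1.2 equiv), acetone, rt→40 °C
Reagents that add atoms: none
Why: Williamson O-alkylation that should select the 4-OH (para to the acyl group, more acidic and unhindered) over the 2-OH, which is hydrogen-bonded to the ketone and flanked on both sides.

Step 10
Reactants: 15 vanillic acid (4-hydroxy-3-methoxybenzoic acid)
Product: 17 4-[(tert-butyldimethylsilyl)oxy]-3-methoxybenzoic acid, via bis-silyl ester 16 (not isolated)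
Conditions: TBSCl (2.4 equiv), imidazole (5 equiv), DMF, rt; then AcOH/H2O/THF (3:1:1), rt
Reagents that add atoms: tert-butyldimethylsilyl chloride (TBSCl), CC(C)(C)[Si](C)(C)Cl
Why: Silylation of phenol and acid followed by selective hydrolysis of the far more labile silyl ester, which leaves the aryl silyl ether in place.

Step 11
Reactants: 14 2-[(tert-butyldimethylsilyl)oxy]-1-{2-hydroxy-3-methoxy-6-(methoxymethoxy)-4-[(3-methylbut-2-en-1-yl)oxy]phenyl}ethan-1-one; 17 4-[(tert-butyldimethylsilyl)oxy]-3-methoxybenzoic acid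
Product: 18 2-{[(tert-butyldimethylsilyl)oxy]acetyl}-6-methoxy-3-(methoxymethoxy)-5-[(3-methylbut-2-en-1-yl)oxy]phenyl 4-[(tert-butyldimethylsilyl)oxy]-3-methoxybenzoate
Conditions: EDC·HCl (1.5 equiv), DMAP (0.5 equiv), CH2Cl2, rt
Reagents that add atoms: none
Why: Steglich carbodiimide/DMAP esterification, in which the acylpyridinium intermediate should be reactive enough to acylate the only free hydroxyl, the hindered 2-OH beside the methoxy group.

Step 12
Reactants: 18 2-{[(tert-butyldimethylsilyl)oxy]acetyl}-6-methoxy-3-(methoxymethoxy)-5-[(3-methylbut-2-en-1-yl)oxy]phenyl 4-[(tert-butyldimethylsilyl)oxy]-3-methoxybenzoate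
Product: 21 3-[(tert-butyldimethylsilyl)oxy]-2-{4-[(tert-butyldimethylsilyl)oxy]-3-methoxyphenyl}-8-methoxy-5-(methoxymethoxy)-7-[(3-methylbut-2-en-1-yl)oxy]-4H-chromen-4-one (3,4'-bis-O-TBS-5-O-MOM ether of the target), via 1,3-diketone 19 (not isolated), via hemiketal 20 (not isolated)
Conditions: LiN(SiMe3)2 (3.2 equiv), THF, −78→0 °C; AcOH quench, extractive work-up; then PPTS (0.2 equiv), 4 Å MS, PhMe, 60 °C
Reagents that add atoms: none
Why: LiN(SiMe3)2 removes a proton from the only enolisable position, the ω-CH2 between the ketone and the silyl ether, and the lithium enolate attacks the carbonyl of the neighbouring aryl ester through a six-membered transition state, expelling the ring-A phenoxide and forming C2–C3 (a Baker–Venkataraman O-to-C acyl shift, the reaction type known for ω-alkoxy- and ω-acyloxy-2-aroyloxyacetophenones on the way to 3-oxygenated flavones). After the acetic acid quench the freed phenol of diketone 19 adds to the new aryl ketone in a 6-exo-trig closure to hemiketal 20, and pyridinium tosylate over molecular sieves should drive loss of water through the oxocarbenium ion stabilised by O1 and ring B to give the chromen-4-one (O1–C2), the standard cyclodehydration of o-hydroxyaryl 1,3-diketones. No stereocentre is present in 21, since the sp3 centres of 19 and 20 form without control and disappear on dehydration. The step needs regiocontrol over which ortho oxygen becomes O1: only the oxygen beside the methoxy group carried the aroyl group and is free after the shift, the other being a MOM ether, so only the 8-methoxy isomer can arise as long as the MOM group outlasts the closure, which is why a weak buffered acid in an aprotic solvent is chosen. It also needs enolisation to win over ester cleavage, which the non-nucleophilic amide base and the lack of α-hydrogens in the aroyl ester should secure. Partial loss of the 3-O-silyl group would be harmless because step 13 removes it in any case.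

Step 13
Reactants: 21 3-[(tert-butyldimethylsilyl)oxy]-2-{4-[(tert-butyldimethylsilyl)oxy]-3-methoxyphenyl}-8-methoxy-5-(methoxymethoxy)-7-[(3-methylbut-2-en-1-yl)oxy]-4H-chromen-4-one
Product: 22 3-hydroxy-2-(4-hydroxy-3-methoxyphenyl)-8-methoxy-5-(methoxymethoxy)-7-[(3-methylbut-2-en-1-yl)oxy]-4H-chromen-4-one
Conditions: Bu4NF (2.2 equiv), AcOH (2.2 equiv), THF, 0 °C, argon
Reagents that add atoms: none
Why: Fluoride-induced Si–O cleavage of the aryl and enol silyl ethers, buffered with acetic acid to protect the flavonol from basic phenoxide conditions, while the MOM acetal and the prenyl ether are inert to fluoride.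

Step 14
Reactants: 22 3-hydroxy-2-(4-hydroxy-3-methoxyphenyl)-8-methoxy-5-(methoxymethoxy)-7-[(3-methylbut-2-en-1-yl)oxy]-4H-chromen-4-one
Product: 23 3,5-dihydroxy-2-(4-hydroxy-3-methoxyphenyl)-8-methoxy-7-[(3-methylbut-2-en-1-yl)oxy]-4H-chromen-4-one (target)
Conditions: HCl (0.5 M in MeOH), THF, 0 °C→rt
Reagents that add atoms: none
Why: Acid-catalysed acetal exchange with methanol (MOM cleavage), expected to be fast for the 5-O-MOM group peri to the C4 carbonyl because the chelated 5-OH is released, so that dilute acid at or below room temperature should not ionise the allylic prenyl ether.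

**Compound list**

1 | methyl 3,5-dihydroxy-4-methoxybenzoate | COC(=O)c1cc(O)c(OC)c(O)c1 | starting material
2 | methyl 3,5-bis(benzyloxy)-4-methoxybenzoate | COC(=O)c1cc(OCc2ccccc2)c(OC)c(OCc2ccccc2)c1 | intermediate
3 | [3,5-bis(benzyloxy)-4-methoxyphenyl]methanol | COc1c(OCc2ccccc2)cc(CO)cc1OCc1ccccc1 | intermediate
4 | 3,5-bis(benzyloxy)-4-methoxybenzaldehyde | COc1c(OCc2ccccc2)cc(C=O)cc1OCc1ccccc1 | intermediate
5 | 3,5-bis(benzyloxy)-4-methoxyphenyl formate | COc1c(OCc2ccccc2)cc(OC=O)cc1OCc1ccccc1 | intermediate (not isolated)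
6 | 3,5-bis(benzyloxy)-4-methoxyphenol | COc1c(OCc2ccccc2)cc(O)cc1OCc1ccccc1 | intermediate
7 | 1,3-bis(benzyloxy)-2-methoxy-5-(methoxymethoxy)benzene | COCOc1cc(OCc2ccccc2)c(OC)c(OCc2ccccc2)c1 | intermediate
8 | ethyl 2-[(tert-butyldimethylsilyl)oxy]acetate | CCOC(=O)CO[Si](C)(C)C(C)(C)C | starting material
9 | 2-[(tert-butyldimethylsilyl)oxy]-N-methoxy-N-methylacetamide | CON(C)C(=O)CO[Si](C)(C)C(C)(C)C | intermediate
10 | [2,4-bis(benzyloxy)-3-methoxy-6-(methoxymethoxy)phenyl]lithium | [Li]c1c(OCOC)cc(OCc2ccccc2)c(OC)c1OCc1ccccc1 | intermediate (not isolated)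
11 | 1-[2,4-bis(benzyloxy)-3-methoxy-6-(methoxymethoxy)phenyl]-2-[(tert-butyldimethylsilyl)oxy]ethan-1-one | O=C(CO[Si](C)(C)C(C)(C)C)c1c(OCOC)cc(OCc2ccccc2)c(OC)c1OCc1ccccc1 | intermediate
12 | 2-[(tert-butyldimethylsilyl)oxy]-1-[2,4-dihydroxy-3-methoxy-6-(methoxymethoxy)phenyl]ethan-1-one | O=C(CO[Si](C)(C)C(C)(C)C)c1c(OCOC)cc(O)c(OC)c1O | intermediate
13 | prenyl bromide (1-bromo-3-methylbut-2-ene) | CC(C)=CCBr | starting material
14 | 2-[(tert-butyldimethylsilyl)oxy]-1-{2-hydroxy-3-methoxy-6-(methoxymethoxy)-4-[(3-methylbut-2-en-1-yl)oxy]phenyl}ethan-1-one | O=C(CO[Si](C)(C)C(C)(C)C)c1c(OCOC)cc(OCC=C(C)C)c(OC)c1O | intermediate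
15 | vanillic acid (4-hydroxy-3-methoxybenzoic acid) | COc1cc(C(=O)O)ccc1O | starting material
16 | tert-butyldimethylsilyl 4-[(tert-butyldimethylsilyl)oxy]-3-methoxybenzoate | COc1cc(C(=O)O[Si](C)(C)C(C)(C)C)ccc1O[Si](C)(C)C(C)(C)C | intermediate (not isolated)
17 | 4-[(tert-butyldimethylsilyl)oxy]-3-methoxybenzoic acid | COc1cc(C(=O)O)ccc1O[Si](C)(C)C(C)(C)C | intermediate
18 | 2-{[(tert-butyldimethylsilyl)oxy]acetyl}-6-methoxy-3-(methoxymethoxy)-5-[(3-methylbut-2-en-1-yl)oxy]phenyl 4-[(tert-butyldimethylsilyl)oxy]-3-methoxybenzoate | O=C(CO[Si](C)(C)C(C)(C)C)c1c(OC(=O)c2ccc(O[Si](C)(C)C(C)(C)C)c(OC)c2)c(OC)c(OCC=C(C)C)cc1OCOC | intermediate (key-step precursor)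
19 | 2-[(tert-butyldimethylsilyl)oxy]-1-{2-hydroxy-3-methoxy-6-(methoxymethoxy)-4-[(3-methylbut-2-en-1-yl)oxy]phenyl}-3-{4-[(tert-butyldimethylsilyl)oxy]-3-methoxyphenyl}propane-1,3-dione (configuration at C2 not defined) | O=C(c1c(O)c(OC)c(OCC=C(C)C)cc1OCOC)C(O[Si](C)(C)C(C)(C)C)C(=O)c1ccc(O[Si](C)(C)C(C)(C)C)c(OC)c1 | intermediate (not isolated)
20 | 3-[(tert-butyldimethylsilyl)oxy]-2-{4-[(tert-butyldimethylsilyl)oxy]-3-methoxyphenyl}-2-hydroxy-8-methoxy-5-(methoxymethoxy)-7-[(3-methylbut-2-en-1-yl)oxy]-2,3-dihydro-4H-chromen-4-one (configuration at C2 and C3 not defined) | COc1cc(C2(O)Oc3c(OC)c(OCC=C(C)C)cc(OCOC)c3C(=O)C2O[Si](C)(C)C(C)(C)C)ccc1O[Si](C)(C)C(C)(C)C | intermediate (not isolated)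
21 | 3-[(tert-butyldimethylsilyl)oxy]-2-{4-[(tert-butyldimethylsilyl)oxy]-3-methoxyphenyl}-8-methoxy-5-(methoxymethoxy)-7-[(3-methylbut-2-en-1-yl)oxy]-4H-chromen-4-one | COc1cc(-c2oc3c(OC)c(OCC=C(C)C)cc(OCOC)c3c(=O)c2O[Si](C)(C)C(C)(C)C)ccc1O[Si](C)(C)C(C)(C)C | intermediate (key-step product)
22 | 3-hydroxy-2-(4-hydroxy-3-methoxyphenyl)-8-methoxy-5-(methoxymethoxy)-7-[(3-methylbut-2-en-1-yl)oxy]-4H-chromen-4-one | COc1cc(-c2oc3c(OC)c(OCC=C(C)C)cc(OCOC)c3c(=O)c2O)ccc1O | intermediate
23 | 3,5-dihydroxy-2-(4-hydroxy-3-methoxyphenyl)-8-methoxy-7-[(3-methylbut-2-en-1-yl)oxy]-4H-chromen-4-one | COc1cc(-c2oc3c(OC)c(OCC=C(C)C)cc(O)c3c(=O)c2O)ccc1O | target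

**Step count**

Total: 14 steps. Longest linear sequence: 12 steps (steps 1–5, 7–9, 11–14); steps 6 and 10 are one-step side branches.

**Steps most likely to fail**

Step 12. The risk is slow or incomplete O-to-C aroyl transfer, because the twisted, doubly ortho-flanked ketone may enolise sluggishly and the crowded ester may instead lose its aroyl group back to phenol 14. The fallback sets out from phenol 14 and acid 17 and avoids ester 18. Acid 17 would be converted with oxalyl chloride and catalytic DMF in CH2Cl2 into 4-[(tert-butyldimethylsilyl)oxy]-3-methoxybenzoyl chloride F1. Phenol 14 would be turned with LiN(SiMe3)2 (4 equiv, THF, −78 °C) into its phenoxide–enolate dianion, which F1 should acylate at carbon in an intermolecular crossed Claisen condensation. Acetic acid quench gives diketone 19, where the fallback comes back to the route, and the PPTS closure of step 12 then leads to 21.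

Step 7. The risk is deprotonation of a benzylic CH2 by n-BuLi followed by [1,2]-Wittig shift, or proton transfer from the α-CH2 of amide 9 to the hindered aryllithium in place of addition. The fallback sets out from arene 7. NBS (1.0 equiv, MeCN, 0 °C) should brominate one of the two equivalent, strongly activated ring positions to give 1,3-bis(benzyloxy)-4-bromo-2-methoxy-5-(methoxymethoxy)benzene F2. Bromine–lithium exchange with n-BuLi at −78 °C, far faster than benzylic deprotonation, gives the same aryllithium 10. This is added at −78 °C to commercial (tert-butyldimethylsilyloxy)acetaldehyde, a much stronger electrophile than the amide, to give the racemic carbinol 1-[2,4-bis(benzyloxy)-3-methoxy-6-(methoxymethoxy)phenyl]-2-[(tert-butyldimethylsilyl)oxy]ethan-1-ol F3. Oxidation with Dess–Martin periodinane (CH2Cl2, NaHCO3, rt) comes back to the route at ketone 11.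

Step 14. The risk is acid ionisation of the allylic 7-O-prenyl ether (loss of the prenyl group or its O-to-C migration) competing with cleavage of the acetal. The fallback replaces the MOM group by a fluoride-labile SEM group, so that no acid meets the prenyl ether after ring closure. It sets out from phenol 6 and comes back to the route only at target 23:
- Phenol 6 with 2-(trimethylsilyl)ethoxymethyl chloride and i-Pr2NEt gives the SEM ether 1,3-bis(benzyloxy)-2-methoxy-5-{[2-(trimethylsilyl)ethoxy]methoxy}benzene F4.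
- Ortho-lithiation to the SEM aryllithium F5 and acylation with amide 9 give the SEM ketone F6.
- Hydrogenolysis gives the SEM diol F7, and prenylation with 13 gives the SEM prenyl ether F8.
- Esterification with 17 gives the SEM ester F9.
- LiN(SiMe3)2 followed by PPTS takes F9 through the SEM diketone F10 and the SEM hemiketal F11 to the 5-O-SEM flavone F12.
- A single treatment with Bu4NF (excess, THF/DMPU, 60 °C, argon) should remove the SEM group and both silyl ethers and give 23.

**Further compounds**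

F1 | step 12 | 4-[(tert-butyldimethylsilyl)oxy]-3-methoxybenzoyl chloride | COc1cc(C(Cl)=O)ccc1O[Si](C)(C)C(C)(C)C
F2 | step 7 | 1,3-bis(benzyloxy)-4-bromo-2-methoxy-5-(methoxymethoxy)benzene | COCOc1cc(OCc2ccccc2)c(OC)c(OCc2ccccc2)c1Br
F3 | step 7 | 1-[2,4-bis(benzyloxy)-3-methoxy-6-(methoxymethoxy)phenyl]-2-[(tert-butyldimethylsilyl)oxy]ethan-1-ol (racemic) | OC(CO[Si](C)(C)C(C)(C)C)c1c(OCOC)cc(OCc2ccccc2)c(OC)c1OCc1ccccc1
F4 | step 14 | 1,3-bis(benzyloxy)-2-methoxy-5-{[2-(trimethylsilyl)ethoxy]methoxy}benzene | COc1c(OCc2ccccc2)cc(OCOCC[Si](C)(C)C)cc1OCc1ccccc1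
F5 | step 14 | [2,4-bis(benzyloxy)-3-methoxy-6-{[2-(trimethylsilyl)ethoxy]methoxy}phenyl]lithium | [Li]c1c(OCOCC[Si](C)(C)C)cc(OCc2ccccc2)c(OC)c1OCc1ccccc1
F6 | step 14 | 1-[2,4-bis(benzyloxy)-3-methoxy-6-{[2-(trimethylsilyl)ethoxy]methoxy}phenyl]-2-[(tert-butyldimethylsilyl)oxy]ethan-1-one | O=C(CO[Si](C)(C)C(C)(C)C)c1c(OCOCC[Si](C)(C)C)cc(OCc2ccccc2)c(OC)c1OCc1ccccc1
F7 | step 14 | 2-[(tert-butyldimethylsilyl)oxy]-1-[2,4-dihydroxy-3-methoxy-6-{[2-(trimethylsilyl)ethoxy]methoxy}phenyl]ethan-1-one | O=C(CO[Si](C)(C)C(C)(C)C)c1c(OCOCC[Si](C)(C)C)cc(O)c(OC)c1O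
F8 | step 14 | 2-[(tert-butyldimethylsilyl)oxy]-1-{2-hydroxy-3-methoxy-4-[(3-methylbut-2-en-1-yl)oxy]-6-{[2-(trimethylsilyl)ethoxy]methoxy}phenyl}ethan-1-one | O=C(CO[Si](C)(C)C(C)(C)C)c1c(OCOCC[Si](C)(C)C)cc(OCC=C(C)C)c(OC)c1O
F9 | step 14 | 2-{[(tert-butyldimethylsilyl)oxy]acetyl}-6-methoxy-5-[(3-methylbut-2-en-1-yl)oxy]-3-{[2-(trimethylsilyl)ethoxy]methoxy}phenyl 4-[(tert-butyldimethylsilyl)oxy]-3-methoxybenzoate | O=C(CO[Si](C)(C)C(C)(C)C)c1c(OC(=O)c2ccc(O[Si](C)(C)C(C)(C)C)c(OC)c2)c(OC)c(OCC=C(C)C)cc1OCOCC[Si](C)(C)C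
F10 | step 14 | 2-[(tert-butyldimethylsilyl)oxy]-1-{2-hydroxy-3-methoxy-4-[(3-methylbut-2-en-1-yl)oxy]-6-{[2-(trimethylsilyl)ethoxy]methoxy}phenyl}-3-{4-[(tert-butyldimethylsilyl)oxy]-3-methoxyphenyl}propane-1,3-dione (configuration at C2 not defined) | O=C(c1c(O)c(OC)c(OCC=C(C)C)cc1OCOCC[Si](C)(C)C)C(O[Si](C)(C)C(C)(C)C)C(=O)c1ccc(O[Si](C)(C)C(C)(C)C)c(OC)c1
F11 | step 14 | 3-[(tert-butyldimethylsilyl)oxy]-2-{4-[(tert-butyldimethylsilyl)oxy]-3-methoxyphenyl}-2-hydroxy-8-methoxy-7-[(3-methylbut-2-en-1-yl)oxy]-5-{[2-(trimethylsilyl)ethoxy]methoxy}-2,3-dihydro-4H-chromen-4-one (configuration at C2 and C3 not defined) | COc1cc(C2(O)Oc3c(OC)c(OCC=C(C)C)cc(OCOCC[Si](C)(C)C)c3C(=O)C2O[Si](C)(C)C(C)(C)C)ccc1O[Si](C)(C)C(C)(C)C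
F12 | step 14 | 3-[(tert-butyldimethylsilyl)oxy]-2-{4-[(tert-butyldimethylsilyl)oxy]-3-methoxyphenyl}-8-methoxy-7-[(3-methylbut-2-en-1-yl)oxy]-5-{[2-(trimethylsilyl)ethoxy]methoxy}-4H-chromen-4-one | COc1cc(-c2oc3c(OC)c(OCC=C(C)C)cc(OCOCC[Si](C)(C)C)c3c(=O)c2O[Si](C)(C)C(C)(C)C)ccc1O[Si](C)(C)C(C)(C)C
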